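## The problem

CNP0265879.1 (26) is a C2-symmetric dimer: two molecules of the lindenane lactone chloranthalactone A (25) are joined head-to-head through a cyclobutane made of C8–C8′ and C9–C9′, both new bonds on the α face (opposite the angular methyl) of each half. In lindenane numbering each half has the cyclopropane C1–C2–C3 cis-fused to cyclopentane ring A (C1–C10–C5–C4–C3), and ring A trans-fused through C5–C10 to cyclohexane ring B (C5 to C10). Each half also carries a quaternary C10 whose methyl C14 is syn to the cyclopropane methylene C2, an exocyclic methylene C15 on C4, and the butenolide C7=C11(C13)–C12(=O)–O–C8 on ring B. Of the twelve stereocentres only four (C1, C3, C5, C10) belong to the monomer; C8 and C9 arise in the dimerisation, where the β-methyl on C10 next to C9 should send the partner to the α face. Within the monomer the cyclopropane carbons can control C10, because reagents approach a bicyclo[3.1.0]hexenone anti to C2. C5 is the awkward centre: its hydrogen lies on the convex face and its carbon substituent on the concave face, cis to C14 and C2, and a trans ring fusion next to a C4 carbonyl is not the thermodynamic one, so C5 must be set kinetically and then kept from enolising. The vinylcyclopropane, the exocyclic methylene and the light- and base-sensitive dienol lactone of 25 will not survive strong acid, electrophilic metals or prolonged base, and must appear late. The feature that opens the way is the α-methylbutenolide on ring B: C7=C11 with C13 is a methyl-capped alkyne, C8–O an aldehyde and C12=O carbon monoxide, tethered through C9–C10–C5–C6, so ring B and the lactone can be made in one cyclocarbonylation.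

## Retrosynthesis

**26 to 25.** The cyclobutane bonds C8–C8′ and C9–C9′ are cut first. This is the only cut that uses the symmetry, and it reduces twelve stereocentres to four. The forward [2+2] photodimerisation must be head-to-head and α,α; biradical stability (oxygen- and lactone-stabilised radicals at C8) and the β-methyl on C10 should provide both.

**25 to 21, 20 and 19.** The C8=C9 double bond is taken back to the 8-H butenolide 21, and C15 is cut from C4 to give ketone 20, masked as dioxolane 19. This keeps the dienol lactone and the vinylcyclopropane out of all but the last two steps. The forward steps need a non-basic methylenation, because the trans-fused ketone 20 can epimerise at C5, and a γ-functionalisation of the butenolide.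

**19 to 17 and 18.** Three bonds are cut at once: C7–C8, C11–C12 and C12–O. Annulating a lactone onto a preformed ring B ketone would need ring B first and then several steps for the butenolide. This cut removes two rings and leaves a bicyclo[3.1.0]hexane with two arms, the yne-aldehyde 17, plus carbon monoxide 18. The forward reaction must be chemoselective for alkyne plus aldehyde. The C8 centre it creates is later erased.

**17 to 16, 14 and 13.** The aldehyde comes from the vinyl group of 14 by hydroboration and oxidation, and the dioxolane from ketone 13. Early methylenation of C4 was considered instead of the ketal, but a borane could not then tell the C4 methylene from the vinyl group. The ketal also locks C5.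

**13 to 11, then 7, 8 and 9.** C10–C9 and C5–C6 are cut. Vinyl Grignard 8 adds to enone 7 anti to the cyclopropane, which sets C10, and the enolate is alkylated with bromide 9. The C5 configuration is not entrusted to the alkylation. A carbon electrophile and a proton should both arrive on the convex face, and only the proton is wanted there, so ketone 11 is re-enolised and protonated kinetically to give 13.

**7 to 5, 4, then 1 and 2.** The cyclopropane bonds C3–C1 and C3–C2 are cut by an epoxide-carbenoid cyclopropanation of 4, and 4 comes from (S)-epichlorohydrin 1 and crotyl Grignard 2. A metal-carbene cyclopropanation of a branched, racemic chain would reach the same bicycle, but the catalyst would have to override an existing stereocentre. Here the absolute configuration comes from 1, and the methyl-bearing carbon is a stereocentre only in passing, since it becomes trigonal in 7.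

## Roads not taken

**Alternative 1:** Ring B is cut at C5–C6 and C9–C10. A chiral oxazaborolidinium triflimide would catalyse the Diels–Alder addition of 2,3-bis(trimethylsilyloxy)buta-1,3-diene A2 to the methyl-bearing alkene of 2-methylcyclohex-2-ene-1,4-dione A1, giving the cis-fused decalindione A3.
- Merits: absolute configuration is set catalytically in the first step, the quaternary C10 is made directly from two trivial partners, and C7/C8 carry oxygen for the lactone.
- Weak points: A3 has a six-membered left ring and a cis fusion. The lindenane needs ring contraction, a cyclopropane, inversion at C5 and differentiation of two ketones, all after the key step.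
- Comparison: this road is better than the chosen plan in how it obtains enantiopurity and C10. The chosen plan starts from the chiral pool and carries a stereocentre that is later erased. Against that, it has the 3/5 bicycle after two steps, and its key step finishes ring B and the lactone together instead of leaving the hardest features for later.

**Alternative 2:** The cyclopropane bonds C3–C1 and C3–C2 are cut. PtCl2 (or Ph3PAuCl with AgSbF6) would activate the alkyne of the ring B propargylic acetate A4; a 1,2-acetoxy shift gives a C3 metal carbene that cyclopropanates the C10 vinyl group, closing ring A and the cyclopropane to give enol acetate A5.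
- Merits: one catalytic, atom-economic step makes ring A, the cyclopropane and the C4 oxygen from a monocyclic ketal, and it needs neither a stoichiometric lithium amide nor a stoichiometric metal carbonyl.
- Weak points: whether C2 ends up syn to C14 depends on the rotamer of a vinyl group on a quaternary carbon. C5 is trigonal in A5 and must later be protonated next to C4, where the cis fusion is favoured. The butenolide still has to be annulated onto the C8 ketone, and A4 needs its own enantioselective entry.
- Comparison: A5 reaches the tricyclic core in fewer steps. The chosen plan fixes the cyclopropane configuration from 1, lets it control C10, settles C5 on a monocyclic ketone before a ketal locks it, and makes the lactone in the ring-forming step.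

**Alternative 3:** Ring A is cut at C3–C4. Zerovalent palladium (Pd2(dba)3, a chiral phosphoramidite, CsOPiv) would insert into enol triflate A6, activate a cyclopropyl methylene C–H by concerted metalation–deprotonation and reductively eliminate to the tricycle A7.
- Merits: ring A closes with C15 already in place, so there is no late methylenation and never an epimerisable C4 ketone. The trans C5/C10 relationship comes from ordinary conjugate addition and trapping on a cyclohexenone.
- Weak points: the catalyst must choose between two diastereotopic cyclopropyl methylenes to put C2 syn to C14. Alkenyl triflates are less established than aryl halides in this C–H functionalisation, and the butenolide remains to be built.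
- Comparison: this road handles C5 and C15 more cleanly than the chosen plan, which needs a kinetic protonation and a late Takai–Lombardo methylenation. The chosen plan sets every stereocentre by established substrate control, and its key step delivers the part of the molecule that A7 still lacks.

Key step: step 9

Remarks on the chemistry:
- α is the face opposite C14; β is the face of C14.
- The C8 centre created in step 9 is drawn with hydrogen β (lactone oxygen equatorial, trans to C14), the epimer expected from a chair-like cyclisation. Either epimer would serve, because C8 becomes trigonal in step 12.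
- The configuration of 5 is assigned on the basis of trans-lithiation of the epoxide with retention at the carbinol carbon.

## Route

Step 1
Reactants: 1 (S)-epichlorohydrin; 2 but-2-en-1-ylmagnesium chloride
Product: 4 (2S)-2-(2-methylbut-3-en-1-yl)oxirane (side-chain epimer mixture), via chlorohydrin 3 (not isolated)
Conditions: CH3CH=CHCH2MgCl (1.1 equiv, no copper salt), THF, −40 → −10 °C; aq. NH4Cl; then aq. NaOH, rt
Reagents that add atoms: none
Why: The Grignard reagent opens the epoxide of 1 at its unsubstituted carbon and reacts through its γ-carbon (allylic transposition, SE2′), giving the α-methylallyl branch; hydroxide then closes the new epoxide by intramolecular Williamson displacement of chloride. The stereocentre of 1 is never touched, so 4 is (2S); the methyl-bearing carbon forms as both epimers and is erased in step 3.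

Step 2
Reactants: 4 (2S)-2-(2-methylbut-3-en-1-yl)oxirane
Product: 5 (1S,2S,5S)-4-methylbicyclo[3.1.0]hexan-2-ol (C4 epimer mixture)
Conditions: lithium 2,2,6,6-tetramethylpiperidide (2 equiv, from the amine and n-BuLi), t-BuOMe, 0 °C → rt
Reagents that add atoms: none
Why: Lithium-amide-induced intramolecular cyclopropanation of an unsaturated terminal epoxide (Hodgson cyclopropanation): the amide removes the epoxide hydrogen trans to the side chain and the α-lithiated epoxide acts as a carbenoid toward the tethered alkene. The carbinol carbon keeps its configuration and, through the trans-lithiated carbenoid, fixes both cyclopropane carbons (hydroxyl trans to the cyclopropane methylene); these become C3 and C1 of the lindenane skeleton.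

Step 3
Reactants: 5 (1S,2S,5S)-4-methylbicyclo[3.1.0]hexan-2-ol
Product: 7 (1S,5R)-4-methylbicyclo[3.1.0]hex-3-en-2-one, via saturated ketone 6 (not isolated)
Conditions: IBX (3 equiv), DMSO, 25 °C then 75 °C
Reagents that add atoms: none
Why: IBX first oxidises the secondary alcohol and on warming dehydrogenates ketone 6 through its enol (IBX dehydrogenation); only C3–C4 can be desaturated because the other α-carbon is a cyclopropane bridgehead. The epimeric methyl centre becomes trigonal, so both epimers of 5 give the single enone 7.

Step 4
Reactants: 7 (1S,5R)-4-methylbicyclo[3.1.0]hex-3-en-2-one; 8 vinylmagnesium bromide; 9 1-bromobut-2-yne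
Product: 11 (1S,4S,5R)-3-(but-2-yn-1-yl)-4-ethenyl-4-methylbicyclo[3.1.0]hexan-2-one (C3 epimer mixture), via bromomagnesium enolate 10 (not isolated)
Conditions: CH2=CHMgBr (1.4 equiv), CuBr·SMe2 (10 mol %), THF, −78 → −30 °C; then DMPU, 9 (2.5 equiv), −30 → 0 °C
Reagents that add atoms: none
Why: Copper-catalysed conjugate addition of the vinyl Grignard reagent occurs on the convex face of the bicyclo[3.1.0]hexenone, anti to the cyclopropane methylene, which sets quaternary C10 with vinyl α and methyl β. The magnesium enolate 10 is then C-alkylated by the propargylic bromide in the presence of DMPU (three-component conjugate addition–enolate alkylation); the configuration at the alkylated carbon is not relied upon because step 5 resets it.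

Step 5
Reactants: 11 (1S,4S,5R)-3-(but-2-yn-1-yl)-4-ethenyl-4-methylbicyclo[3.1.0]hexan-2-one
Product: 13 (1S,3R,4S,5R)-3-(but-2-yn-1-yl)-4-ethenyl-4-methylbicyclo[3.1.0]hexan-2-one, via potassium enolate 12 (not isolated)
Conditions: KN(SiMe3)2 (1.3 equiv), THF, −78 → 0 °C; then 2,6-di-tert-butyl-4-methylphenol (3 equiv), −78 °C
Reagents that add atoms: none
Why: Only the ring CH bearing the butynyl group can be deprotonated (the other α-carbon is the cyclopropane bridgehead), so both epimers of 11 converge on enolate 12. Kinetic protonation by the hindered phenol should occur on the convex face, anti to the cyclopropane methylene and the C10 methyl, placing hydrogen α and the butynyl group β, trans to the vinyl group (3R); it uses the same facial bias that would send a carbon electrophile to the wrong side.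

Step 6
Reactants: 13 (1S,3R,4S,5R)-3-(but-2-yn-1-yl)-4-ethenyl-4-methylbicyclo[3.1.0]hexan-2-one
Product: 14 (1S,3R,4S,5R)-3-(but-2-yn-1-yl)-4-ethenyl-4-methylspiro[bicyclo[3.1.0]hexane-2,2'-[1,3]dioxolane]
Conditions: (Me3SiOCH2)2 (3 equiv), Me3SiOTf (10 mol %), CH2Cl2, −78 → −20 °C; pyridine quench
Reagents that add atoms: 1,2-bis(trimethylsilyloxy)ethane, C[Si](C)(C)OCCO[Si](C)(C)C
Why: Noyori ketalisation runs under aprotic conditions at low temperature, where the hindered ketone does not enolise, so the kinetically set centre next to the carbonyl is preserved. The dioxolane then blocks epimerisation and removes the only competing carbonyl for step 9.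

Step 7
Reactants: 14 (1S,3R,4S,5R)-3-(but-2-yn-1-yl)-4-ethenyl-4-methylspiro[bicyclo[3.1.0]hexane-2,2'-[1,3]dioxolane]
Product: 16 2-[(1S,3R,4S,5R)-3-(but-2-yn-1-yl)-4-methylspiro[bicyclo[3.1.0]hexane-2,2'-[1,3]dioxolan]-4-yl]ethan-1-ol, via B-alkyl-9-borabicyclononane 15 (not isolated)
Conditions: 9-BBN (1.5 equiv), THF, 0 °C → rt; then 3 M NaOH, 30% H2O2, 0 °C → rt
Reagents that add atoms: hydrogen peroxide, OO
Why: Brown hydroboration–oxidation: 9-BBN places boron on the terminal carbon of the monosubstituted alkene and reacts far more slowly with the internal alkyne; alkaline peroxide replaces boron by hydroxyl. No stereocentre is formed.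

Step 8
Reactants: 16 2-[(1S,3R,4S,5R)-3-(but-2-yn-1-yl)-4-methylspiro[bicyclo[3.1.0]hexane-2,2'-[1,3]dioxolan]-4-yl]ethan-1-ol
Product: 17 2-[(1S,3R,4S,5R)-3-(but-2-yn-1-yl)-4-methylspiro[bicyclo[3.1.0]hexane-2,2'-[1,3]dioxolan]-4-yl]acetaldehyde
Conditions: Dess–Martin periodinane (1.3 equiv), NaHCO3, CH2Cl2, 0 °C → rt
Reagents that add atoms: none
Why: Dess–Martin oxidation under buffered conditions gives the aldehyde without touching the ketal or the alkyne; the aldehyde hangs on a CH2 next to a quaternary carbon, so nothing can epimerise.

Step 9
Reactants: 17 2-[(1S,3R,4S,5R)-3-(but-2-yn-1-yl)-4-methylspiro[bicyclo[3.1.0]hexane-2,2'-[1,3]dioxolan]-4-yl]acetaldehyde; 18 carbon monoxide (delivered as a ligand of Mo(CO)6)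
Product: 19 (8βH)-4,4-ethylenedioxy-15-norlind-7(11)-en-12,8-olide (tetracyclic α-methylbutenolide ketal; C14 and C2 β, H5 α, lactone oxygen α)
Conditions: Mo(CO)6 (1.2 equiv), DMSO (10 equiv), toluene, 100 °C
Reagents that add atoms: molybdenum hexacarbonyl Mo(CO)6 as carrier of 18, [Mo].[C-]#[O+].[C-]#[O+].[C-]#[O+].[C-]#[O+].[C-]#[O+].[C-]#[O+]
Why: DMSO-assisted loss of CO from Mo(CO)6 gives a zerovalent molybdenum carbonyl fragment that binds the C7≡C11 alkyne and the C8=O aldehyde of 17; oxidative cyclisation forms C7–C8 and an oxamolybdacyclopentene, CO migrates into the Mo–C11 bond and C–O reductive elimination forms C12–O and releases the butenolide. The closest known reaction type is the Mo(CO)6/DMSO hetero-Pauson–Khand cyclocarbonylation of methyl-capped oct-6-ynals to cyclohexane-fused α-methylbutenolides, the same 1,7-yne-aldehyde pattern as in 17. Ring B closes in the oxidative cyclisation as a six-membered carbocycle (6-exo-dig with respect to the alkyne) and the lactone closes as a five-membered ring in the insertion–reductive elimination, so three bonds and two rings arise in one formal [2+2+1] event. The one new stereocentre, C8, is set in the oxidative cyclisation: in the chair-like ring B imposed by the trans arms on C5 and C10 the C8–O bond must lie in the plane of the metallacycle and is therefore equatorial, trans to the axial C14 methyl, which gives 8β-H; the centre is erased in step 12, so its control is not required. The selectivity that matters is chemoselectivity: the dioxolane removes the only other carbonyl, no alkene is present, and the methyl cap on the alkyne disfavours alkyne oligomerisation and supplies C13. The trans arms on adjacent ring carbons hold alkyne and aldehyde within reach, and the aldehyde cannot epimerise.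

Step 10
Reactants: 19 (8βH)-4,4-ethylenedioxy-15-norlind-7(11)-en-12,8-olide
Product: 20 (8βH)-4-oxo-15-norlind-7(11)-en-12,8-olide
Conditions: PPTS (20 mol %), acetone/H2O (9:1), 50 °C
Reagents that add atoms: water, O
Why: Acid-catalysed ketal hydrolysis; the cyclopropyl-stabilised oxocarbenium ion forms readily, so a weak acid suffices and the trans ring fusion next to the freed ketone is not equilibrated. The butenolide is inert under these conditions.

Step 11
Reactants: 20 (8βH)-4-oxo-15-norlind-7(11)-en-12,8-olide
Product: 21 (8βH)-linda-4(15),7(11)-dien-12,8-olide (8,9-dihydrochloranthalactone A)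
Conditions: Zn, CH2Br2, TiCl4, THF/CH2Cl2, 0 °C → rt
Reagents that add atoms: dibromomethane, BrCBr
Why: Takai–Lombardo methylenation: the non-basic zinc–titanium methylene reagent converts hindered, enolisable ketones into methylene compounds without epimerisation and does not attack lactones. It is preferred to a Wittig ylide, which would deprotonate C5 or the γ-position of the butenolide.

Step 12
Reactants: 21 (8βH)-linda-4(15),7(11)-dien-12,8-olide
Product: 25 chloranthalactone A [(1R,3S,5S,10S)-linda-4(15),7(11),8-trien-12,8-olide], via lithium furanolate 22 (not isolated), via C8 phenylselenide 23 (not isolated), via C8 selenoxide 24 (not isolated)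
Conditions: LiN(SiMe3)2 (1.2 equiv), THF, −78 °C; PhSeCl (1.1 equiv), −78 °C; then 30% H2O2, pyridine, 0 °C → rt, in the dark
Reagents that add atoms: none
Why: The amide removes the γ-hydrogen at C8 to give the aromatic 2-oxidofuran 22, which PhSeCl attacks at C8 (the α-carbon C11 is blocked by its methyl group); oxidation gives selenoxide 24, whose syn-elimination can only use a C9 hydrogen and so installs C8=C9 in conjugation with the butenolide (selenoxide elimination). The C8 stereocentre disappears, so its configuration in 21 and 23 does not matter.

Step 13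
Reactants: 25 chloranthalactone A (two molecules)
Product: 26 CNP0265879.1, the C2-symmetric head-to-head cyclobutane dimer of 25 (C8–C8′ and C9–C9′ on the α faces; 8β-O and 9β-H in each half)
Conditions: hν (365 nm), thioxanthen-9-one (10 mol %), degassed CH2Cl2 (0.3 M), rt
Reagents that add atoms: none
Why: Triplet-sensitised [2+2] photodimerisation: the excited dienol lactone bonds through its terminus C9 to C9′ of a ground-state molecule, giving a 1,4-biradical whose centres C8 and C8′ are stabilised by oxygen and by the unsaturated lactone, and ring closure forms C8–C8′ (head-to-head). Both molecules should react on the α face, away from the axial C14 methyl next to C9 and the β cyclopropane; for two molecules of the same enantiomer this pairing can only give the C2-symmetric anti dimer, which sets C8, C9, C8′ and C9′ as in 26.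

## Compound list

1 | (S)-epichlorohydrin, (2S)-2-(chloromethyl)oxirane | ClC[C@@H]1CO1 | starting material
2 | but-2-en-1-ylmagnesium chloride (crotylmagnesium chloride) | CC=CC[Mg]Cl | starting material
3 | (2S)-1-chloro-4-methylhex-5-en-2-ol (C4 epimer mixture) | ClC[C@@H](O)CC(C)C=C | intermediate
4 | (2S)-2-(2-methylbut-3-en-1-yl)oxirane (side-chain epimer mixture) | C=CC(C)C[C@H]1CO1 | intermediate
5 | (1S,2S,5S)-4-methylbicyclo[3.1.0]hexan-2-ol (C4 epimer mixture, OH trans to the cyclopropane CH2) | CC1C[C@H](O)[C@H]2C[C@@H]12 | intermediate
6 | (1S,5S)-4-methylbicyclo[3.1.0]hexan-2-one (C4 epimer mixture) | CC1CC(=O)[C@H]2C[C@@H]12 | intermediate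
7 | (1S,5R)-4-methylbicyclo[3.1.0]hex-3-en-2-one | CC1=CC(=O)[C@H]2C[C@@H]12 | intermediate
8 | vinylmagnesium bromide | C=C[Mg]Br | starting material
9 | 1-bromobut-2-yne | CC#CCBr | starting material
10 | bromomagnesium (1S,4S,5R)-4-ethenyl-4-methylbicyclo[3.1.0]hex-2-en-2-olate | C1=C(O[Mg]Br)[C@H]2C[C@H]2[C@]1(C)C=C | intermediate
11 | (1S,4S,5R)-3-(but-2-yn-1-yl)-4-ethenyl-4-methylbicyclo[3.1.0]hexan-2-one (C3 epimer mixture) | CC#CCC1C(=O)[C@H]2C[C@H]2[C@]1(C)C=C | intermediate
12 | potassium (1S,4S,5R)-3-(but-2-yn-1-yl)-4-ethenyl-4-methylbicyclo[3.1.0]hex-2-en-2-olate | CC#CCC1=C([O-])[C@H]2C[C@H]2[C@]1(C)C=C.[K+] | intermediate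
13 | (1S,3R,4S,5R)-3-(but-2-yn-1-yl)-4-ethenyl-4-methylbicyclo[3.1.0]hexan-2-one | CC#CC[C@H]1C(=O)[C@H]2C[C@H]2[C@]1(C)C=C | intermediate
14 | (1S,3R,4S,5R)-3-(but-2-yn-1-yl)-4-ethenyl-4-methylspiro[bicyclo[3.1.0]hexane-2,2'-[1,3]dioxolane] | CC#CC[C@H]1C2(OCCO2)[C@H]3C[C@H]3[C@]1(C)C=C | intermediate
15 | 9-{2-[(1S,3R,4S,5R)-3-(but-2-yn-1-yl)-4-methylspiro[bicyclo[3.1.0]hexane-2,2'-[1,3]dioxolan]-4-yl]ethyl}-9-borabicyclo[3.3.1]nonane | CC#CC[C@H]1C2(OCCO2)[C@H]3C[C@H]3[C@]1(C)CCB4C5CCCC4CCC5 | intermediate
16 | 2-[(1S,3R,4S,5R)-3-(but-2-yn-1-yl)-4-methylspiro[bicyclo[3.1.0]hexane-2,2'-[1,3]dioxolan]-4-yl]ethan-1-ol | CC#CC[C@H]1C2(OCCO2)[C@H]3C[C@H]3[C@]1(C)CCO | intermediate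
17 | 2-[(1S,3R,4S,5R)-3-(but-2-yn-1-yl)-4-methylspiro[bicyclo[3.1.0]hexane-2,2'-[1,3]dioxolan]-4-yl]acetaldehyde | CC#CC[C@H]1C2(OCCO2)[C@H]3C[C@H]3[C@]1(C)CC=O | intermediate
18 | carbon monoxide | [C-]#[O+] | starting material
19 | (8βH)-4,4-ethylenedioxy-15-norlind-7(11)-en-12,8-olide | CC1=C2C[C@H]3C4(OCCO4)[C@H]5C[C@H]5[C@]3(C)C[C@@H]2OC1=O | intermediate
20 | (8βH)-4-oxo-15-norlind-7(11)-en-12,8-olide | CC1=C2C[C@H]3C(=O)[C@H]4C[C@H]4[C@]3(C)C[C@@H]2OC1=O | intermediate
21 | (8βH)-linda-4(15),7(11)-dien-12,8-olide | CC1=C2C[C@H]3C(=C)[C@H]4C[C@H]4[C@]3(C)C[C@@H]2OC1=O | intermediate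
22 | lithium 2-furanolate of 21 (C12–O−, furan C11=C12 and C7=C8) | Cc1c([O-])oc2c1C[C@H]1C(=C)[C@H]3C[C@H]3[C@]1(C)C2.[Li+] | intermediate
23 | 8-(phenylselanyl)linda-4(15),7(11)-dien-12,8-olide (C8 configuration immaterial) | CC1=C2C[C@H]3C(=C)[C@H]4C[C@H]4[C@]3(C)CC2([Se]c5ccccc5)OC1=O | intermediate
24 | 8-(phenylseleninyl)linda-4(15),7(11)-dien-12,8-olide | CC1=C2C[C@H]3C(=C)[C@H]4C[C@H]4[C@]3(C)CC2([Se](=O)c5ccccc5)OC1=O | intermediate
25 | chloranthalactone A, (1R,3S,5S,10S)-linda-4(15),7(11),8-trien-12,8-olide | CC1=C2C[C@H]3C(=C)[C@H]4C[C@H]4[C@]3(C)C=C2OC1=O | intermediate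
26 | CNP0265879.1, C2-symmetric head-to-head [2+2] dimer of 25 (C8–C8′, C9–C9′, α faces) | C=C1[C@H]2C[C@H]2[C@@]2(C)[C@H]1CC1=C(C)C(=O)O[C@]13[C@H]2[C@H]1[C@@]2(C)[C@@H]4C[C@@H]4C(=C)[C@@H]2CC2=C(C)C(=O)O[C@@]213 | target

## Step count and risks

Total step count: 13. Longest linear sequence: 13 steps (1 to 26); the route is linear, with 2, 8, 9 and 18 entering as building blocks.

**Step 9 (key step).** Oxidative cyclisation may be slow because the aldehyde sits next to a quaternary carbon; at 100 °C alkyne oligomerisation or loss of the aldehyde at the metal could then compete. Fallback, stepwise instead of one-pot: from 17, low-valent titanium generated from Ti(OiPr)4 and i-PrMgCl couples the alkyne and the aldehyde reductively, and iodine cleaves the C11–Ti bond to give the (7Z)-11-iodo-12,15-dinorlind-7(11)-en-8α-ol ketal F1. Carbonylative lactonisation of F1 with PdCl2(PPh3)2, CO (1 atm) and K2CO3 closes the butenolide and returns to 19.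

**Step 5.** Facial discrimination in the protonation may be poor, because the α-vinyl and β-methyl groups on C10 are similar in size and only the cyclopropane methylene tips the balance. Enolisation of the hindered ketone may be incomplete, or O-protonation may be followed by uncontrolled ketonisation. If the enolate turns out to be attacked mainly on the β face, the major epimer of 11 from step 4 is already 13 and step 5 is dropped. Fallback with reagent control added to substrate control: from 12, Me3SiCl gives the trimethylsilyl enol ether {[(1S,4S,5R)-3-(but-2-yn-1-yl)-4-ethenyl-4-methylbicyclo[3.1.0]hex-2-en-2-yl]oxy}trimethylsilane F2. F2 is protonated at −78 °C by a Lewis-acid-assisted chiral Brønsted acid (SnCl4 with the matched enantiomer of BINOL, 2,6-dimethylphenol as stoichiometric proton source), returning to 13.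

**Step 4.** C-alkylation of the hindered magnesium enolate may be slow, which would allow O-alkylation, proton transfer or coupling of the vinyl metal with 9. Fallback using a cationic electrophile: from 7, the conjugate addition is run with Me3SiCl to give {[(1S,4S,5R)-4-ethenyl-4-methylbicyclo[3.1.0]hex-2-en-2-yl]oxy}trimethylsilane F3. F3 is alkylated in a Nicholas reaction with hexacarbonyl(μ-but-2-yn-1-ol)dicobalt F4 (from but-2-yn-1-ol and Co2(CO)8) and BF3·OEt2 to give the Co2(CO)6 complex of 11, F5. Oxidative decomplexation of F5 with (NH4)2Ce(NO3)6 returns to 11.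

**Step 2.** One of the two methyl epimers of 4 must cyclise with its methyl group on the concave face; if that is slow, carbenoid side reactions (amide addition, dimerisation) would lower throughput, and step 1 may also give some linear crotyl product. Fallback, methyl introduced after the cyclopropanation: from 1, allylmagnesium chloride gives (2S)-1-chlorohex-5-en-2-ol F6, and NaOH closes it to (2S)-2-(but-3-en-1-yl)oxirane F7. Lithium 2,2,6,6-tetramethylpiperidide converts F7 into (1S,2S,5R)-bicyclo[3.1.0]hexan-2-ol F8. IBX oxidises F8 through (1S,5R)-bicyclo[3.1.0]hexan-2-one F9 to (1S,5S)-bicyclo[3.1.0]hex-3-en-2-one F10. Me2CuLi with Me3SiCl adds methyl anti to the cyclopropane to give the trimethylsilyl enol ether of 4-methylbicyclo[3.1.0]hexan-2-one F11, and Saegusa–Ito oxidation of F11 with Pd(OAc)2 in MeCN returns to 7.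

**Step 12.** Selenenylation may occur at C11 instead of C8, the allylic C8 selenoxide may undergo [2,3]-sigmatropic shift instead of syn-elimination, or the selenenic acid may add to the exocyclic methylene. Fallback by hydroxylation and dehydration: from 21, i-Pr3SiOTf and Et3N give the 2-(triisopropylsilyloxy)furan F12. Dimethyldioxirane at −78 °C oxidises F12 at C8 to the 8-hydroxylinda-4(15),7(11)-dien-12,8-olide F13, and p-TsOH in warm benzene dehydrates the hemiketal F13 to 25.

## Further compounds

F1 | step 9 | (7Z)-4,4-ethylenedioxy-11-iodo-12,15-dinorlind-7(11)-en-8α-ol | C/C(I)=C1\C[C@H]2C3(OCCO3)[C@H]4C[C@H]4[C@]2(C)C[C@@H]1O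
F2 | step 5 | {[(1S,4S,5R)-3-(but-2-yn-1-yl)-4-ethenyl-4-methylbicyclo[3.1.0]hex-2-en-2-yl]oxy}trimethylsilane | CC#CCC1=C(O[Si](C)(C)C)[C@H]2C[C@H]2[C@]1(C)C=C
F3 | step 4 | {[(1S,4S,5R)-4-ethenyl-4-methylbicyclo[3.1.0]hex-2-en-2-yl]oxy}trimethylsilane | C1=C(O[Si](C)(C)C)[C@H]2C[C@H]2[C@]1(C)C=C
F4 | step 4 | hexacarbonyl(μ-but-2-yn-1-ol)dicobalt | CC#CCO.[Co].[Co].[C-]#[O+].[C-]#[O+].[C-]#[O+].[C-]#[O+].[C-]#[O+].[C-]#[O+]
F5 | step 4 | Co2(CO)6 complex of (1S,4S,5R)-3-(but-2-yn-1-yl)-4-ethenyl-4-methylbicyclo[3.1.0]hexan-2-one | CC#CCC1C(=O)[C@H]2C[C@H]2[C@]1(C)C=C.[Co].[Co].[C-]#[O+].[C-]#[O+].[C-]#[O+].[C-]#[O+].[C-]#[O+].[C-]#[O+]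
F6 | step 2 | (2S)-1-chlorohex-5-en-2-ol | ClC[C@@H](O)CCC=C
F7 | step 2 | (2S)-2-(but-3-en-1-yl)oxirane | C=CCC[C@H]1CO1
F8 | step 2 | (1S,2S,5R)-bicyclo[3.1.0]hexan-2-ol | O[C@H]1CC[C@@H]2C[C@H]12
F9 | step 2 | (1S,5R)-bicyclo[3.1.0]hexan-2-one | O=C1CC[C@@H]2C[C@H]12
F10 | step 2 | (1S,5S)-bicyclo[3.1.0]hex-3-en-2-one | O=C1C=C[C@@H]2C[C@H]12
F11 | step 2 | trimethylsilyl enol ether of 4-methylbicyclo[3.1.0]hexan-2-one (methyl anti to the cyclopropane CH2) | C[Si](C)(C)OC1=C[C@@H](C)[C@@H]2C[C@H]12
F12 | step 12 | 2-(triisopropylsilyloxy)furan derived from 21 | Cc1c(O[Si](C(C)C)(C(C)C)C(C)C)oc2c1C[C@H]1C(=C)[C@H]3C[C@H]3[C@]1(C)C2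
F13 | step 12 | 8-hydroxylinda-4(15),7(11)-dien-12,8-olide (C8 configuration immaterial) | CC1=C2C[C@H]3C(=C)[C@H]4C[C@H]4[C@]3(C)CC2(O)OC1=O
A1 | alternative 1 | 2-methylcyclohex-2-ene-1,4-dione | CC1=CC(=O)CCC1=O
A2 | alternative 1 | 2,3-bis(trimethylsilyloxy)buta-1,3-diene | C=C(O[Si](C)(C)C)C(=C)O[Si](C)(C)C
A3 | alternative 1 | cis-4a-methyl-6,7-bis(trimethylsilyloxy)-2,3,4a,5,8,8a-hexahydronaphthalene-1,4-dione | C[C@@]12CC(O[Si](C)(C)C)=C(O[Si](C)(C)C)C[C@@H]1C(=O)CCC2=O
A4 | alternative 2 | 8-ethynyl-7-ethenyl-7-methyl-1,4-dioxaspiro[4.5]decan-8-yl acetate (C7 as in the target, C8 unspecified) | C#CC1(OC(C)=O)CCC2(OCCO2)C[C@@]1(C)C=C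
A5 | alternative 2 | tricyclic C4 enol acetate with ring A and cyclopropane (C8 dioxolane) | CC(=O)OC1=C2CCC3(OCCO3)C[C@@]2(C)[C@@H]2C[C@H]12
A6 | alternative 3 | 1-(trans-7-cyclopropyl-7-methyl-1,4-dioxaspiro[4.5]decan-8-yl)ethenyl trifluoromethanesulfonate | C=C(OS(=O)(=O)C(F)(F)F)[C@@H]1CCC2(OCCO2)C[C@@]1(C)C1CC1
A7 | alternative 3 | lindenane tricycle with exocyclic C4 methylene (C8 dioxolane) | C=C1[C@H]2C[C@H]2[C@@]2(C)[C@H]1CCC1(OCCO1)C2
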